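Early readings show the climb, with red at 76% by 5.00 h, so read the late ones to find where each flask stops.

| flask | starting material | remark | time |
|---|---|---|---|
| teal | 25 mM | run made earlier |  |
| red | 46 mM | run made earlier |  |
| cedar | 40 mM |  | 0.50 d |
| birch | 20 mM |  | 2.0 d |

| run | time / h | product / % | starting material / % |
|---|---|---|---|
| teal | 2.00 | 42 | 58 |
| teal | 5.00 | 62 | 38 |
| teal | 10.0 | 70 | 28 |
| teal | 15.0 | 80 | 23 |
| teal | 20.0 | 78 | 28 |
| teal | 25.0 | 81 | 17 |
| teal | 30.0 | 76 | 13 |
| red | 5.00 | 76 | 24 |
| red | 10.0 | 81 | 15 |
| red | 15.0 | 87 | 16 |
| red | 20.0 | 84 | 15 |
| red | 25.0 | 84 | 11 |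
| red | 30.0 | 87 | 13 |

(each reading ± 2 percentage points)

- in percentages every species weighs as the starting material in it: one product counts as two
- what may be going on: 2 starting material <-> product

- which of the two ends with the higher amount of product, in percent of the starting material charged ("neither" if they lie within 2 percentage points) (cedar / birch / neither)
- product at the end, in percent of the starting material charged, cedar
- product at the end, in percent of the starting material charged, birch

Take the equilibrium constant of the dimerisation, K = [product]/[starting material] squared, as the working quantity. One product counts as two, so a plateau share x of a charge c means [product] = x·c/2 and [starting material] = c minus x·c.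

Average the product readings from 15.0 h onward. Teal gives 78.8%, so K reads 349 M⁻¹. Red gives 85.5%, so K reads 442 M⁻¹. Carry their mean, 395 M⁻¹.

Solved for x, this K gives cedar a plateau of 83.7% and birch 77.8%, so cedar stands higher. Birch runs longer than teal's 30.0 h, so expect birch at its plateau. Cedar's 12 h exceeds the 10.0 h at which red read 81%, but not by much, so expect cedar a little under its plateau.

The forecast, whose numbers differ slightly from this reckoning, says cedar, 83% and 79%: “Cedar ends about 4 points higher, which is only a modest margin.”

The flask gives cedar, with cedar at 82.5% and birch at 78.4%.

    2 starting material ⇌ product (K = 420 M⁻¹, k = 0.00230 M⁻¹ s⁻¹)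

Cedar's relaxation half-life of 0.115 d is shorter than its 12 h, yet at ten times that time, 5.00 d, cedar reaches 84.2%, higher than at the asked time by 1.7 percentage points. Birch stays at 78.4% at 20.0 d.

Now charge cedar's flask with 68 mM for the same time: K gives a plateau of 87.3%, and the flask gives 87.0%.

The readings were computed for an exercise.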